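Late in this flask, at 10 d, I wanted the average chain length and the part of the free monomer reacted.

| flask | free monomer | transfer agent | pre-initiator | impurity | remark | time |
|---|---|---|---|---|---|---|
| Sunday's | 3 M | 0.30 M | 10 mol% | 100 mM | the very flask that is asked about, followed so far |  |
| flask | 3.0 M | 0.300 M | 10 mol% | 100 mM |  | 10 d |

Sunday's run (percent of the free monomer charged)

| time / d | monomer in chains / % | free monomer / % |
|---|---|---|
| 0.833 | 2 | 100 |
| 1.67 | 1 | 99 |
| 2.50 | 11 | 85 |
| 3.00 | 21 | 78 |
| 4.00 | 39 | 65 |

(scatter of a reading: 1.5 percentage points)

- the average divides the monomer in chains by the number of chains begun, living and dead together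
- steps that have been proposed: free monomer + initiator -> living end + monomer in chains; free monomer + living end -> monomer in chains + living end; living end + transfer agent -> dead chain; pre-initiator -> initiator; initiator + impurity -> spent initiator; free monomer -> decomposition product
- the earlier runs do not show the number of chains; that part of a forecast is a guess

- average number of monomer units in a chain (chains begun, living or dead) at 10 d
- part of the free monomer that has reacted at 10 d

On the proposed steps, pre-initiator releases initiator. Initiator is spent on impurity or starts a living end on free monomer, and transfer agent turns a living end into a dead chain. So I subtracted first. The pre-initiator charge, 0.300 M, less the impurity, 0.1 M, gave 0.200 M. I called this the surplus, the initiator left for starting chains once the impurity has taken its share.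

But the surplus is a ceiling, not a count at 10 d. Free monomer still read 99% at 1.67 d. I took that delay, the induction period, as the time release needed to pay the impurity. The logarithm of charge over surplus, divided by that scattered delay, gave a rough release constant of 0.243 d⁻¹. That left 0.174 M of chains begun by 10 d, which is a guess.

Next I went to logarithms. The logarithm of free monomer fell by 0.179 d⁻¹ over the last readings. Held steady, that left 22.2% at 10 d. But my chain count averaged 0.0637 M during those readings and 0.130 M afterwards, about twice as many. Scaling the slope by that left 7.28%. That in turn let no chain die, and the readings do not show the number of chains. So I took the middle on the logarithmic scale, which gave 87.3% reacted and, counting reacted monomer as monomer in chains, an average of 15.1.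

The forecast gave 72% reacted, less than my figure, and an average of 13, reading “living ends near steady state, with transfer killing them”.

The flask gave an average of 14.8, with 89.4% reacted.

free monomer + initiator → living end + monomer in chains (k = 7.11 × 10⁻⁶ L mol⁻¹ s⁻¹); free monomer + living end → monomer in chains + living end, rate k2*[living end]*[free monomer] (k = 3.07 × 10⁻⁵ L mol⁻¹ s⁻¹); living end + transfer agent → dead chain (kL = 4.60 × 10⁻⁶ L mol⁻¹ s⁻¹); pre-initiator → initiator (k = 4.60 × 10⁻⁶ s⁻¹); initiator + impurity → spent initiator (k = 0.0334 L mol⁻¹ s⁻¹); free monomer → decomposition product (k = 2.24 × 10⁻⁸ s⁻¹) Its living ends and dead chains together stood at 0.179 M at 10 d, against my 0.174 M. A neighbouring flask had 2.5 mol% of pre-initiator, all else the same. There the same subtraction gave a surplus of −0.0250 M, below zero. That neighbouring flask still held 27% of its impurity at 10 d, and 97.1% of its charged monomer stood as free monomer, with 1.00% in chains.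

(Readings and results are calculated with made-up constants; noise was put on by code.)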